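South-east carries less catalyst than noon but twice the time of noon's last reading, so let us put a number on your hunch that the two cancel.

in all of them: starting material 0.20 M

| charge | second substrate | free catalyst | remark | time |
|---|---|---|---|---|
| noon | 0.20 M | 30 mM | run made earlier |  |
| summer | 0.20 M | 35 mM | run made earlier |  |
| south-east | 0.200 M | 20 mM |  | 30 min |
| south-west | 0.200 M | 24 mM |  | 30 min |
| north-west | 0.200 M | 29 mM |  | 30 min |

| run | time / min | starting material / % | target / % | catalyst intermediate A / % |
|---|---|---|---|---|
| noon | 1.33 | 93.2 | 7.0 | 0 |
| noon | 2.50 | 89.1 | 9.4 | 1.3 |
| noon | 4.00 | 83.0 | 14.6 | 1.6 |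
| noon | 8.00 | 71.3 | 29.0 | 1.4 |
| noon | 15.0 | 51.6 | 45.8 | 0 |
| summer | 1.33 | 93.2 | 5.6 | 2.6 |
| summer | 4.00 | 81.2 | 17.2 | 1.2 |
| summer | 8.00 | 66.6 | 32.8 | 0.5 |
| summer | 10.0 | 61.0 | 38.8 | 1.3 |
| summer | 15.0 | 45.7 | 54.5 | 0.1 |

(scatter of a reading: 1 percentage point)

- amounts and yields of target count crystals too
- given per volume of solution although it is solid: crystals
- the numbers in the tables scatter by 1 percentage point (one standard deviation)
- candidate steps: catalyst intermediate B -> free catalyst + second product; crystals <-> target; catalyst intermediate A -> free catalyst + target; second substrate + free catalyst <-> catalyst intermediate B; starting material + free catalyst <-> catalyst intermediate A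

1. which of these there is most of at the end, counted by the starting material in it, south-east (catalyst intermediate A / starting material / target)
2. which of these there is most of at the end, counted by the starting material in it, south-west (catalyst intermediate A / starting material / target)
3. which of these there is most of at the end, counted by the starting material in it, north-west (catalyst intermediate A / starting material / target)
4. the largest of these amounts at the end, in percent of the starting material charged, south-east
5. the largest of these amounts at the end, in percent of the starting material charged, south-west
6. the largest of these amounts at the end, in percent of the starting material charged, north-west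

1. We follow f, the fraction of the charge of starting material left. At 15.0 min, f and target sum to 97.4 % in noon and 100 % in summer, and the highest reading of catalyst intermediate A is 2.6 %. So we take target as one minus f.

2. We try a pseudo-first-order fall, f = exp(−κ × catalyst charge × time). Noon's last reading gives a first κ of 1.47 /M/min.

3. We put that back into summer. It gives f = 46.2 %, and the reading is 45.7 % with a scatter of 1 percentage point, so we keep the catalyst charge as a plain factor. Summer's own κ is 1.49 /M/min.

4. Going round once more, we carry their mean, κ = 1.48 /M/min, the fall in ln f per unit of catalyst charge and of time. It is read with both substrates charged equally.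

5. South-east gets 1.33 times noon's catalyst × time, so the two do not cancel. We reckon target at 58.9 % in south-east, 65.6 % in south-west and 72.4 % in north-west. This reaches past summer's catalyst × time, so it is an extrapolation.

The forecast names target, target and target at 59 %, 65 % and 72 %, holding that “the rate is first order in catalyst”.

The flasks give target at 58.5 % in south-east, target at 65.7 % in south-west and target at 73.1 % in north-west.

    catalyst intermediate B → free catalyst + second product (k = 0.894 /min)
    crystals ⇌ target, rate k2*(cs2 - [target]) while solid is left; crystals form when [target] > cs2 (solubility = 0.110 M, k = 1.64 /min)
    catalyst intermediate A → free catalyst + target (k = 4.08 /min)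
    second substrate + free catalyst ⇌ catalyst intermediate B (K = 13.4 /M, k = 1.51 /M/min)
    starting material + free catalyst ⇌ catalyst intermediate A (K = 4.60 /M, k = 2.10 /M/min)

In south-east, κ gives f = 41.1 %, and the flask holds 41.2 %. The neighbour is south-east with 0.50 M of second substrate, a charge that κ never saw. The same reckoning again gives 41.1 %, but the neighbour has 50 % left and 49.6 % target. Its own κ is 1.15 /M/min, lower than the carried one. At 30.0 min, catalyst intermediate B holds 30.7 % of the catalyst charged in the neighbour, against 13.5 % in south-east.

(The runs come from a simulation with made-up constants; the scatter is artificial.)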